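Ring A (rings A–E in SMILES order) is a phloroglucinol carrying the ether oxygen to ring B on C2, between the hydroxylated C1 and C3, with the third hydroxyl on C5: the oxygenation pattern of a folded triketide. The route therefore disconnects the ring A C1–C2 bond. A methyl 3,5-dioxohexanoate that already carries the ring B aryloxy group on C6 is closed by an intramolecular Claisen condensation, which forms ring A and leaves the most hindered diaryl ether of that ring in place without any aryl–oxygen coupling. Rings C, D and E are then added to the ring B phenol by three fluorobenzaldehyde substitution/Dakin cycles, and one global demethylation ends the synthesis.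

Key step: step 5

Remark: the target is achiral, so no stereocenter has to be set or protected.
Remark: 2-fluoro-4,6-dimethoxybenzaldehyde and 4-fluoro-2,6-dimethoxybenzaldehyde are taken as catalogue compounds; if they must be made, both are Vilsmeier–Haack formylation products of commercial 1-fluoro-3,5-dimethoxybenzene.
Remark: the ring B phenol is alkylated with a chloroacetic N-methoxy-N-methylamide so that the dianion acylation stops cleanly at the ketone stage; the methyl ester of the cyclisation precursor is kept so that methoxide is a degenerate nucleophile in the key step.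

Step 1
Reactants: 1 syringaldehyde (4-hydroxy-3,5-dimethoxybenzaldehyde)
Product: 2 4-(benzyloxy)-3,5-dimethoxybenzaldehyde
Conditions: BnBr, K2CO3, DMF, 60 °C
Reagents that add atoms: benzyl bromide, BrCc1ccccc1
Why: Williamson ether synthesis, in which the phenoxide of 1 (acidified by the para formyl group) should be benzylated on oxygen by SN2 while the aldehyde is untouched by carbonate.

Step 2
Reactants: 2 4-(benzyloxy)-3,5-dimethoxybenzaldehyde
Product: 4 4-(benzyloxy)-3,5-dimethoxyphenol, via aryl formate 3 (not isolated)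
Conditions: mCPBA, CH2Cl2, 0 °C to rt; then K2CO3 (cat.), MeOH, rt
Reagents that add atoms: mCPBA (3-chloroperoxybenzoic acid), OOC(=O)c1cccc(Cl)c1
Why: Baeyer–Villiger (Dakin-type) oxidation, in which the electron-rich trialkoxyaryl group migrates in the peracid adduct in preference to hydride to give formate 3, which base-catalysed methanolysis should cleave to the phenol without touching the benzyl or methyl ethers.

Step 3
Reactants: 4 4-(benzyloxy)-3,5-dimethoxyphenol; 5 2-chloro-N-methoxy-N-methylacetamide
Product: 6 2-[4-(benzyloxy)-3,5-dimethoxyphenoxy]-N-methoxy-N-methylacetamide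
Conditions: K2CO3, NaI (cat.), DMF, 60 °C
Reagents that add atoms: none
Why: Williamson ether synthesis, in which the unhindered phenoxide of 4 should displace chloride from the carbonyl-activated carbon of 5 (iodide catalysis by Finkelstein exchange) while the N-methoxy-N-methylamide is inert to carbonate.

Step 4
Reactants: 6 2-[4-(benzyloxy)-3,5-dimethoxyphenoxy]-N-methoxy-N-methylacetamide; 7 methyl acetoacetate
Product: 9 methyl 6-[4-(benzyloxy)-3,5-dimethoxyphenoxy]-3,5-dioxohexanoate, via methyl acetoacetate dianion 8 (not isolated)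
Conditions: 7 (2 equiv), NaH, THF, 0 °C; n-BuLi, 0 °C; then 6, −78 to 0 °C; cold aq. HCl
Reagents that add atoms: none
Why: Claisen-type C-acylation of a 1,3-dicarbonyl dianion, in which the terminal carbanion of 8 (its most nucleophilic site) adds to the N-methoxy-N-methylamide to give a chelated tetrahedral adduct that persists until the acidic quench, so the acidic triketide product should neither consume dianion nor be attacked a second time.

Step 5
Reactants: 9 methyl 6-[4-(benzyloxy)-3,5-dimethoxyphenoxy]-3,5-dioxohexanoate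
Product: 10 2-[4-(benzyloxy)-3,5-dimethoxyphenoxy]benzene-1,3,5-triol
Conditions: NaOMe (5 equiv), degassed MeOH, reflux, Ar; then 1 M HCl, 0 °C
Reagents that add atoms: none
Why: Methoxide equilibrates the enolates of 9, and the minor dianion deprotonated at C4 and C6 attacks the non-enolised ester carbon C1 through C6, expels methoxide and gives the 2-aryloxycyclohexane-1,3,5-trione tautomer of 10, which aromatises at once to the phloroglucinol (as its phenoxide) and is released on acidification. The closest known reaction is the intramolecular Claisen (Dieckmann-type) condensation that converts δ-keto esters into cyclohexane-1,3-diones and 3,5-dioxoalkanoates into phloroglucinols, the laboratory version of polyketide ring closure. Ring A closes in the 6-(enolendo)-exo-trig mode, because the C5=C6 enolate bond lies inside the new ring and the ester carbonyl outside it, a mode that is favoured for six-membered rings; no stereocenter is created. The step needs C-acylation through C6 instead of O-acylation through the C5 enolate oxygen, which would give a 4-hydroxy-2-pyrone: the aryloxy substituent makes C6 markedly more acidic than a methyl terminus, the methyl ester/methoxide pair renders ester exchange degenerate and allows methanolysis of any pyrone back to 9, and aromatisation withdraws the C-acylated product irreversibly. Because the ring A–ring B ether oxygen is already attached to C6, no aryl–oxygen coupling at the doubly flanked C2 of ring A is needed.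

Step 6
Reactants: 10 2-[4-(benzyloxy)-3,5-dimethoxyphenoxy]benzene-1,3,5-triol
Product: 11 2-[4-(benzyloxy)-3,5-dimethoxyphenoxy]-1,3,5-trimethoxybenzene
Conditions: Me2SO4, K2CO3, acetone, reflux, Ar
Reagents that add atoms: dimethyl sulfate, COS(=O)(=O)OC
Why: Williamson O-methylation with a hard sulfate electrophile under carbonate in acetone, the conditions that convert phloroglucinol itself into its trimethyl ether, should cap the three ring A hydroxyls with little C-methylation and leave the benzyl ether in place.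

Step 7
Reactants: 11 2-[4-(benzyloxy)-3,5-dimethoxyphenoxy]-1,3,5-trimethoxybenzene
Product: 12 2,6-dimethoxy-4-(2,4,6-trimethoxyphenoxy)phenol
Conditions: H2 (1 atm), 10% Pd/C (palladium on carbon), EtOAc–MeOH, rt
Reagents that add atoms: none
Why: Catalytic hydrogenolysis of the benzyl aryl ether should free only the ring B C4 hydroxyl, since aryl methyl ethers and the diaryl ether are inert to hydrogen over palladium.

Step 8
Reactants: 12 2,6-dimethoxy-4-(2,4,6-trimethoxyphenoxy)phenol; 13 2-fluoro-4,6-dimethoxybenzaldehyde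
Product: 14 2-[2,6-dimethoxy-4-(2,4,6-trimethoxyphenoxy)phenoxy]-4,6-dimethoxybenzaldehyde (rings A–B–C, formyl on ring C)
Conditions: Cs2CO3, DMSO, 110 °C, Ar
Reagents that add atoms: none
Why: Nucleophilic aromatic substitution (addition–elimination), in which the phenoxide of 12 adds to the fluorine-bearing carbon of 13, the ortho formyl group stabilises the anionic σ-adduct, both methoxy groups are meta to the reacting carbon and so do not deactivate it, and fluoride is lost.

Step 9
Reactants: 14 2-[2,6-dimethoxy-4-(2,4,6-trimethoxyphenoxy)phenoxy]-4,6-dimethoxybenzaldehyde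
Product: 16 2-[2,6-dimethoxy-4-(2,4,6-trimethoxyphenoxy)phenoxy]-4,6-dimethoxyphenol, via aryl formate 15 (not isolated)
Conditions: mCPBA, CH2Cl2, 0 °C; then K2CO3 (cat.), degassed MeOH, rt
Reagents that add atoms: mCPBA (3-chloroperoxybenzoic acid), OOC(=O)c1cccc(Cl)c1
Why: Baeyer–Villiger (Dakin-type) oxidation, in which the 2,4,6-trioxygenated aryl group of ring C migrates readily and methanolysis of formate 15 should unveil the ring C hydroxyl that becomes the ether oxygen to ring D.

Step 10
Reactants: 16 2-[2,6-dimethoxy-4-(2,4,6-trimethoxyphenoxy)phenoxy]-4,6-dimethoxyphenol; 17 4-fluoro-2,6-dimethoxybenzaldehyde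
Product: 18 4-{2-[2,6-dimethoxy-4-(2,4,6-trimethoxyphenoxy)phenoxy]-4,6-dimethoxyphenoxy}-2,6-dimethoxybenzaldehyde (rings A–D, formyl on ring D)
Conditions: Cs2CO3, DMSO, 110 °C, Ar
Reagents that add atoms: none
Why: Nucleophilic aromatic substitution, in which the phenoxide of 16 attacks the fluorine-bearing carbon para to the formyl group of 17, a position without ortho substituents that should tolerate the hindered nucleophile.

Step 11
Reactants: 18 4-{2-[2,6-dimethoxy-4-(2,4,6-trimethoxyphenoxy)phenoxy]-4,6-dimethoxyphenoxy}-2,6-dimethoxybenzaldehyde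
Product: 20 4-{2-[2,6-dimethoxy-4-(2,4,6-trimethoxyphenoxy)phenoxy]-4,6-dimethoxyphenoxy}-2,6-dimethoxyphenol, via aryl formate 19 (not isolated)
Conditions: mCPBA, CH2Cl2, 0 °C; then K2CO3 (cat.), degassed MeOH, rt
Reagents that add atoms: mCPBA (3-chloroperoxybenzoic acid), OOC(=O)c1cccc(Cl)c1
Why: Baeyer–Villiger (Dakin-type) oxidation followed by formate methanolysis, as in step 9, should replace the ring D formyl group by the hydroxyl flanked by two methoxy groups.

Step 12
Reactants: 20 4-{2-[2,6-dimethoxy-4-(2,4,6-trimethoxyphenoxy)phenoxy]-4,6-dimethoxyphenoxy}-2,6-dimethoxyphenol; 17 4-fluoro-2,6-dimethoxybenzaldehyde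
Product: 21 4-(4-{2-[2,6-dimethoxy-4-(2,4,6-trimethoxyphenoxy)phenoxy]-4,6-dimethoxyphenoxy}-2,6-dimethoxyphenoxy)-2,6-dimethoxybenzaldehyde (rings A–E, formyl on ring E)
Conditions: Cs2CO3, DMSO, 110 °C, Ar
Reagents that add atoms: none
Why: Nucleophilic aromatic substitution of the same type as step 10, in which the 2,6-dimethoxyphenoxide of 20 displaces the para-activated fluoride of a second equivalent of 17 to attach ring E.

Step 13
Reactants: 21 4-(4-{2-[2,6-dimethoxy-4-(2,4,6-trimethoxyphenoxy)phenoxy]-4,6-dimethoxyphenoxy}-2,6-dimethoxyphenoxy)-2,6-dimethoxybenzaldehyde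
Product: 23 4-(4-{2-[2,6-dimethoxy-4-(2,4,6-trimethoxyphenoxy)phenoxy]-4,6-dimethoxyphenoxy}-2,6-dimethoxyphenoxy)-2,6-dimethoxyphenol, via aryl formate 22 (not isolated)
Conditions: mCPBA, CH2Cl2, 0 °C; then K2CO3 (cat.), degassed MeOH, rt
Reagents that add atoms: mCPBA (3-chloroperoxybenzoic acid), OOC(=O)c1cccc(Cl)c1
Why: Baeyer–Villiger (Dakin-type) oxidation and methanolysis should convert the ring E formyl group into the central hydroxyl of the future pyrogallol unit.

Step 14
Reactants: 23 4-(4-{2-[2,6-dimethoxy-4-(2,4,6-trimethoxyphenoxy)phenoxy]-4,6-dimethoxyphenoxy}-2,6-dimethoxyphenoxy)-2,6-dimethoxyphenol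
Product: 24 2-(4-{2-[3,5-dihydroxy-4-(3,4,5-trihydroxyphenoxy)phenoxy]-3,5-dihydroxyphenoxy}-3,5-dihydroxyphenoxy)benzene-1,3,5-triol (CNP0227069.0)
Conditions: BBr3 (excess), CH2Cl2, −78 °C to rt, Ar; then MeOH/H2O, 0 °C
Reagents that add atoms: none
Why: Lewis-acid ether cleavage, in which BBr3 coordinates each of the eleven methoxy oxygens and bromide removes the methyl group by SN2, whereas the diaryl ether bonds offer no sp3 carbon for this attack and should survive, so hydrolysis of the aryl borates should give the dodecahydroxy target.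

Compound list
1 | syringaldehyde (4-hydroxy-3,5-dimethoxybenzaldehyde) | COc1cc(C=O)cc(OC)c1O | starting material
2 | 4-(benzyloxy)-3,5-dimethoxybenzaldehyde | COc1cc(C=O)cc(OC)c1OCc1ccccc1 | intermediate
3 | 4-(benzyloxy)-3,5-dimethoxyphenyl formate (not isolated) | COc1cc(OC=O)cc(OC)c1OCc1ccccc1 | intermediate
4 | 4-(benzyloxy)-3,5-dimethoxyphenol | COc1cc(O)cc(OC)c1OCc1ccccc1 | intermediate
5 | 2-chloro-N-methoxy-N-methylacetamide | CON(C)C(=O)CCl | starting material
6 | 2-[4-(benzyloxy)-3,5-dimethoxyphenoxy]-N-methoxy-N-methylacetamide | CON(C)C(=O)COc1cc(OC)c(OCc2ccccc2)c(OC)c1 | intermediate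
7 | methyl acetoacetate | COC(=O)CC(C)=O | starting material
8 | methyl acetoacetate dianion, sodium lithium salt (not isolated) | [CH2-]C(=O)[CH-]C(=O)OC.[Na+].[Li+] | intermediate
9 | methyl 6-[4-(benzyloxy)-3,5-dimethoxyphenoxy]-3,5-dioxohexanoate | COC(=O)CC(=O)CC(=O)COc1cc(OC)c(OCc2ccccc2)c(OC)c1 | intermediate
10 | 2-[4-(benzyloxy)-3,5-dimethoxyphenoxy]benzene-1,3,5-triol | Oc1cc(O)c(Oc2cc(OC)c(OCc3ccccc3)c(OC)c2)c(O)c1 | intermediate
11 | 2-[4-(benzyloxy)-3,5-dimethoxyphenoxy]-1,3,5-trimethoxybenzene | COc1cc(OC)c(Oc2cc(OC)c(OCc3ccccc3)c(OC)c2)c(OC)c1 | intermediate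
12 | 2,6-dimethoxy-4-(2,4,6-trimethoxyphenoxy)phenol | COc1cc(OC)c(Oc2cc(OC)c(O)c(OC)c2)c(OC)c1 | intermediate
13 | 2-fluoro-4,6-dimethoxybenzaldehyde | COc1cc(F)c(C=O)c(OC)c1 | starting material
14 | 2-[2,6-dimethoxy-4-(2,4,6-trimethoxyphenoxy)phenoxy]-4,6-dimethoxybenzaldehyde | COc1cc(OC)c(Oc2cc(OC)c(Oc3cc(OC)cc(OC)c3C=O)c(OC)c2)c(OC)c1 | intermediate
15 | 2-[2,6-dimethoxy-4-(2,4,6-trimethoxyphenoxy)phenoxy]-4,6-dimethoxyphenyl formate (not isolated) | COc1cc(OC)c(Oc2cc(OC)c(Oc3cc(OC)cc(OC)c3OC=O)c(OC)c2)c(OC)c1 | intermediate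
16 | 2-[2,6-dimethoxy-4-(2,4,6-trimethoxyphenoxy)phenoxy]-4,6-dimethoxyphenol | COc1cc(OC)c(Oc2cc(OC)c(Oc3cc(OC)cc(OC)c3O)c(OC)c2)c(OC)c1 | intermediate
17 | 4-fluoro-2,6-dimethoxybenzaldehyde | COc1cc(F)cc(OC)c1C=O | starting material
18 | 4-{2-[2,6-dimethoxy-4-(2,4,6-trimethoxyphenoxy)phenoxy]-4,6-dimethoxyphenoxy}-2,6-dimethoxybenzaldehyde | COc1cc(OC)c(Oc2cc(OC)c(Oc3cc(OC)cc(OC)c3Oc3cc(OC)c(C=O)c(OC)c3)c(OC)c2)c(OC)c1 | intermediate
19 | 4-{2-[2,6-dimethoxy-4-(2,4,6-trimethoxyphenoxy)phenoxy]-4,6-dimethoxyphenoxy}-2,6-dimethoxyphenyl formate (not isolated) | COc1cc(OC)c(Oc2cc(OC)c(Oc3cc(OC)cc(OC)c3Oc3cc(OC)c(OC=O)c(OC)c3)c(OC)c2)c(OC)c1 | intermediate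
20 | 4-{2-[2,6-dimethoxy-4-(2,4,6-trimethoxyphenoxy)phenoxy]-4,6-dimethoxyphenoxy}-2,6-dimethoxyphenol | COc1cc(OC)c(Oc2cc(OC)c(Oc3cc(OC)cc(OC)c3Oc3cc(OC)c(O)c(OC)c3)c(OC)c2)c(OC)c1 | intermediate
21 | 4-(4-{2-[2,6-dimethoxy-4-(2,4,6-trimethoxyphenoxy)phenoxy]-4,6-dimethoxyphenoxy}-2,6-dimethoxyphenoxy)-2,6-dimethoxybenzaldehyde | COc1cc(OC)c(Oc2cc(OC)c(Oc3cc(OC)cc(OC)c3Oc3cc(OC)c(Oc4cc(OC)c(C=O)c(OC)c4)c(OC)c3)c(OC)c2)c(OC)c1 | intermediate
22 | 4-(4-{2-[2,6-dimethoxy-4-(2,4,6-trimethoxyphenoxy)phenoxy]-4,6-dimethoxyphenoxy}-2,6-dimethoxyphenoxy)-2,6-dimethoxyphenyl formate (not isolated) | COc1cc(OC)c(Oc2cc(OC)c(Oc3cc(OC)cc(OC)c3Oc3cc(OC)c(Oc4cc(OC)c(OC=O)c(OC)c4)c(OC)c3)c(OC)c2)c(OC)c1 | intermediate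
23 | 4-(4-{2-[2,6-dimethoxy-4-(2,4,6-trimethoxyphenoxy)phenoxy]-4,6-dimethoxyphenoxy}-2,6-dimethoxyphenoxy)-2,6-dimethoxyphenol | COc1cc(OC)c(Oc2cc(OC)c(Oc3cc(OC)cc(OC)c3Oc3cc(OC)c(Oc4cc(OC)c(O)c(OC)c4)c(OC)c3)c(OC)c2)c(OC)c1 | intermediate
24 | 2-(4-{2-[3,5-dihydroxy-4-(3,4,5-trihydroxyphenoxy)phenoxy]-3,5-dihydroxyphenoxy}-3,5-dihydroxyphenoxy)benzene-1,3,5-triol (CNP0227069.0) | Oc1cc(O)c(Oc2cc(O)c(Oc3cc(O)cc(O)c3Oc3cc(O)c(Oc4cc(O)c(O)c(O)c4)c(O)c3)c(O)c2)c(O)c1 | target

Total step count: 14.
Longest linear sequence: 14 steps (1 to 24).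

Steps most likely to fail

Step 5. The ring closure may run through the C5 enolate oxygen (lactonisation to the 4-hydroxy-2-pyrone) or be overtaken by methoxide-induced retro-Claisen fragmentation before C6 acylates C1. The fallback builds the ring A–ring B ether by the substitution/oxidation logic used for the later rings. It sets out from 17, which should be substituted by commercial 2,4,6-trimethoxyphenol F1 (Cs2CO3, DMSO, 110 °C) to give 2,6-dimethoxy-4-(2,4,6-trimethoxyphenoxy)benzaldehyde F2. Baeyer–Villiger oxidation of F2 with mCPBA should give 2,6-dimethoxy-4-(2,4,6-trimethoxyphenoxy)phenyl formate F3, and methanolysis (K2CO3, MeOH) returns to the route at 12.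

Step 8. The substitution may stall, because a di-ortho-substituted phenoxide has to attack a carbon next to the formyl group of a donor-substituted ring, and the aldehyde may degrade under base at the higher temperature then required. The fallback replaces addition–elimination by a copper-catalysed Ullmann ether synthesis. It sets out from 12, which should couple with 2-bromo-4,6-dimethoxybenzaldehyde F4 (CuI, picolinic acid, K3PO4, DMSO, 90 °C), where the ortho formyl group assists the copper insertion, and it comes back to the route at 14.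

Step 14. Cleavage of the eleven methyl ethers may stay incomplete, and the free polyphenol may oxidise in air during isolation. The fallback changes from direct isolation to a derivatise-and-release sequence. It sets out from 23: the crude product of exhaustive BBr3 demethylation is peracetylated at once (Ac2O, pyridine) to the dodecaacetate of the target F5, a neutral, air-stable compound that can be chromatographed away from under-demethylated material. Acid-catalysed methanolysis of F5 (HCl from AcCl in degassed MeOH, Ar) then comes back to the route at 24.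

Further compounds
F1 | step 5 | 2,4,6-trimethoxyphenol | COc1cc(OC)c(O)c(OC)c1
F2 | step 5 | 2,6-dimethoxy-4-(2,4,6-trimethoxyphenoxy)benzaldehyde | COc1cc(OC)c(Oc2cc(OC)c(C=O)c(OC)c2)c(OC)c1
F3 | step 5 | 2,6-dimethoxy-4-(2,4,6-trimethoxyphenoxy)phenyl formate | COc1cc(OC)c(Oc2cc(OC)c(OC=O)c(OC)c2)c(OC)c1
F4 | step 8 | 2-bromo-4,6-dimethoxybenzaldehyde | COc1cc(Br)c(C=O)c(OC)c1
F5 | step 14 | dodecaacetate of the target (all twelve hydroxyls of 24 acetylated) | CC(=O)Oc1cc(OC(C)=O)c(Oc2cc(OC(C)=O)c(Oc3cc(OC(C)=O)cc(OC(C)=O)c3Oc3cc(OC(C)=O)c(Oc4cc(OC(C)=O)c(OC(C)=O)c(OC(C)=O)c4)c(OC(C)=O)c3)c(OC(C)=O)c2)c(OC(C)=O)c1
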